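**Retrosynthetic overview**

1. Numbering: oxane ring A is O1′, C2′ (spiro carbon, the same atom as C8 of the bicycle), C3′(Me), C4′(OAc), C5′(Me), C6′(Me). The 2‑oxabicyclo[2.2.2]octane is C1(H), O2, C3(=O), C4(Me), C5(=O), C6(Me), C7(Me), C8. Lactone ring B is C1/O2/C3/C4/C8/C7 and cyclohexanone ring C is C1/C6/C5/C4/C8/C7.
2. Last disconnection: the C4–C8 bond, which closes rings B and C together. The enol of a β‑keto‑δ‑lactone adds to the ring‑A oxocarbenium ion. Ring A (hemiketal) and the δ‑lactone C1/O2/C3/C4/C5/C6 form just before, from the acyclic seco ester 21.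
3. Key disconnection: bonds C4′–C5′ and C2′–C3′, made together by a three‑component nickel‑catalysed conjunctive coupling. The partners are a secondary alkyl boronate (C5′, C6′), a (Z)‑propenyl unit (C3′, C4′) and meso anhydride 11 (C8, C7, C1, C6, C5), which is opened with desymmetrisation.
4. Enabling feature: in ring A, C4′(O)–C3′(Me) is a syn β‑oxy/α‑methyl pair lying between a secondary alkyl carbon (C5′) and the spiro carbon C2′, which is a ketone carbon at the ketal level. In addition, C7(Me)–C1(O)–C6(Me) is an anti,anti triad flanked by two carbonyl‑level carbons (C8 and C5), that is, a hidden meso glutarate.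
5. Order of ring formation: temporary anhydride ring (step 7, opened in step 8), then oxane ring A and the δ‑lactone, then rings B and C (all in step 11). C4 and C3 come from a methylmalonate half ester (step 9).

Key step: step 8

Assumption: (2S,3S)‑2,3‑dimethyloxirane, (Z)‑1‑bromoprop‑1‑ene and methyl hydrogen methylmalonate are taken as purchasable, and C4 (introduced in step 9 between two carbonyls) is carried as an epimer mixture until the bridging in step 11 fixes it.

**Route**

Step 1
Reactants: 1 (2S,3S)-2,3-dimethyloxirane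
Product: 2 (2S,3R)-3-(4,4,5,5-tetramethyl-1,3,2-dioxaborolan-2-yl)butan-2-ol
Conditions: B2pin2, CuI (10 mol %), LiOtBu (20 mol %), MeOH (2 equiv), THF, rt
Reagents that add atoms: bis(pinacolato)diboron CC1(C)OB(OC1(C)C)B1OC(C)(C)C(C)(C)O1
Why: Copper‑catalysed ring‑opening borylation of an epoxide, in which the boryl–copper species (monovalent copper) should attack the C2‑symmetric trans‑epoxide in an SN2 manner with inversion (both carbons give the same product), setting the C–B centre (future C5′) and leaving the carbinol centre (future C6′) untouched.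

Step 2
Reactants: 2 (2S,3R)-3-(4,4,5,5-tetramethyl-1,3,2-dioxaborolan-2-yl)butan-2-ol
Product: 3 tert-butyldimethyl{[(2S,3R)-3-(4,4,5,5-tetramethyl-1,3,2-dioxaborolan-2-yl)butan-2-yl]oxy}silane
Conditions: TBSCl, imidazole, DMF, rt
Reagents that add atoms: tert-butyldimethylsilyl chloride CC(C)(C)[Si](C)(C)Cl
Why: Standard silylation of a secondary alcohol, which removes the acidic proton before the organolithium of step 8 and gives a β‑silyloxy group that should not eliminate from the boron ate complex; no stereocentre is touched.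

Step 3
Reactants: 4 methacrolein; 5 isopropenylmagnesium bromide
Product: 6 2,4-dimethylpenta-1,4-dien-3-ol
Conditions: THF, −78 → 0 °C; aq. NH4Cl
Reagents that add atoms: none
Why: Grignard 1,2‑addition to the enal gives the achiral bis‑allylic carbinol that holds C8, C7, C1, C6 and C5 of the target in symmetric form.

Step 4
Reactants: 6 2,4-dimethylpenta-1,4-dien-3-ol
Product: 7 tert-butyl[(2,4-dimethylpenta-1,4-dien-3-yl)oxy]dimethylsilane
Conditions: TBSCl, imidazole, DMF, rt
Reagents that add atoms: tert-butyldimethylsilyl chloride CC(C)(C)[Si](C)(C)Cl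
Why: Standard silylation, which installs the allylic silyloxy group that directs the hydroboration of step 5 and protects the C1 oxygen until step 11.

Step 5
Reactants: 7 tert-butyl[(2,4-dimethylpenta-1,4-dien-3-yl)oxy]dimethylsilane
Product: 8 meso-(2R,3s,4S)-3-[(tert-butyldimethylsilyl)oxy]-2,4-dimethylpentane-1,5-diol
Conditions: 9-BBN (2.4 equiv), THF, 0 °C → rt; then NaOH, 30 % H2O2, 0 °C
Reagents that add atoms: hydrogen peroxide OO
Why: Two‑directional Still–Barrish hydroboration–oxidation, in which 9‑BBN should add to each 1,1‑disubstituted alkene, giving the anti,anti (meso) triad that becomes C7/C1/C6.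

Step 6
Reactants: 8 meso-(2R,3s,4S)-3-[(tert-butyldimethylsilyl)oxy]-2,4-dimethylpentane-1,5-diol
Product: 10 meso-(2R,3r,4S)-3-[(tert-butyldimethylsilyl)oxy]-2,4-dimethylpentanedioic acid, via meso dialdehyde 9 (not isolated)
Conditions: (COCl)2, DMSO, CH2Cl2, −78 °C; Et3N, → 0 °C; then NaClO2, NaH2PO4, 2-methylbut-2-ene, t-BuOH/H2O, 0 °C → rt
Reagents that add atoms: sodium chlorite [Na+].[O-]Cl=O
Why: Swern oxidation activates both hydroxyls before any carbonyl exists, so no lactol or lactone should intercept the dialdehyde, and Pinnick oxidation then gives the diacid without epimerising the α‑methyl centres.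

Step 7
Reactants: 10 meso-(2R,3r,4S)-3-[(tert-butyldimethylsilyl)oxy]-2,4-dimethylpentanedioic acid
Product: 11 meso-(3R,4r,5S)-4-[(tert-butyldimethylsilyl)oxy]-3,5-dimethyloxane-2,6-dione
Conditions: DCC, CH2Cl2, 0 °C → rt
Reagents that add atoms: none
Why: Carbodiimide cyclodehydration closes the six‑membered anhydride under neutral conditions, so the all‑cis arrangement of the three substituents should be retained.

Step 8
Reactants: 3 tert-butyldimethyl{[(2S,3R)-3-(4,4,5,5-tetramethyl-1,3,2-dioxaborolan-2-yl)butan-2-yl]oxy}silane; 12 (Z)-1-bromoprop-1-ene; 11 meso-(3R,4r,5S)-4-[(tert-butyldimethylsilyl)oxy]-3,5-dimethyloxane-2,6-dione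
Product: 16 (2S,3S,4R,6S,7R,8S,9S)-3,9-bis[(tert-butyldimethylsilyl)oxy]-7-hydroxy-2,4,6,8-tetramethyl-5-oxodecanoic acid, via (Z)-prop-1-enyllithium 13 (not isolated), via lithium alkenylborate 14 (not isolated), via boryl keto acid 15 (not isolated)
Conditions: 12, t-BuLi (2 equiv), Et2O, −78 °C; 3, −78 → 0 °C; then 11, Ni(cod)2 (10 mol %), (R,R)- or (S,S)-N,N′-dimethyl-1,2-diphenylethane-1,2-diamine (12 mol %, the enantiomer matched with 3), THF, 0 °C → rt; then pH 7 buffer, 30 % H2O2, 0 °C; 1 M HCl
Reagents that add atoms: hydrogen peroxide OO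
Why: Proposed new method: zerovalent nickel carrying the chiral diamine should insert into one of the two enantiotopic acyl C–O bonds of meso anhydride 11, and the acylnickel carboxylate (divalent nickel) then binds the (Z)‑propenyl group of ate complex 14 and induces a 1,2‑metallate shift of the secondary alkyl group from boron to the α‑carbon anti to nickel (bond C4′–C5′), after which C(sp3)–C(acyl) reductive elimination forms bond C2′–C3′ and buffered peroxide oxidises the C4′–B bond with retention. The closest known reaction types are the nickel‑catalysed conjunctive cross‑coupling of alkenylboron ate complexes with acyl electrophiles (acid chlorides give β‑boryl ketones) and the metal‑catalysed alkylative desymmetrisation of meso glutaric anhydrides by organozinc reagents; new here is their merger on a cyclic meso anhydride with a pinacol‑boron ate complex that carries a stereodefined secondary migrating group. The step closes no ring: it opens the anhydride ring, and ring A closes only in step 11 by hemiketalisation onto the ketone made here. C5′ migrates with retention and C6′ is not touched, while C4′ and C3′ arise by stereospecific anti addition of the migrating carbon and the acyl group across the (Z)‑alkene, which gives the required syn C4′–O/C3′–Me pair, and the alkene face is set by the chiral ligand on nickel. The choice between the enantiotopic carbonyls, which decides how the preformed anti,anti triad C7/C1/C6 sits relative to the western centres, is likewise under ligand control. The step needs the conjunctive pathway to outrun direct acyl transfer of the propenyl group and decarbonylation of the α‑branched acylnickel species, and the four‑coordinate oxygen‑ligated boron (slow transmetalation), the electron‑rich 1,2‑disubstituted alkene and fast reductive elimination from an acyl(alkyl)nickel centre should secure this.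

Step 9
Reactants: 16 (2S,3S,4R,6S,7R,8S,9S)-3,9-bis[(tert-butyldimethylsilyl)oxy]-7-hydroxy-2,4,6,8-tetramethyl-5-oxodecanoic acid; 17 3-methoxy-2-methyl-3-oxopropanoic acid
Product: 20 methyl (2RS,4S,5S,6R,8S,9R,10S,11S)-5,11-bis[(tert-butyldimethylsilyl)oxy]-9-hydroxy-2,4,6,8,10-pentamethyl-3,7-dioxododecanoate, via magnesium malonate 18 (not isolated), via acyl imidazole 19 (not isolated)
Conditions: CDI (1.05 equiv), THF, rt, 1 h; then 18 (from 17 and Mg(OEt)2, THF), rt → 40 °C; 1 M HCl
Reagents that add atoms: none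
Why: Masamune–Brooks C‑acylation, in which the acid is converted selectively to its imidazolide (the hindered secondary hydroxyl reacts far more slowly with CDI), the magnesium malonate half ester is acylated and decarboxylation gives the β‑keto ester; the new α‑centre (C4) is left as a mixture because step 11 sets it.

Step 10
Reactants: 20 methyl (2RS,4S,5S,6R,8S,9R,10S,11S)-5,11-bis[(tert-butyldimethylsilyl)oxy]-9-hydroxy-2,4,6,8,10-pentamethyl-3,7-dioxododecanoate
Product: 21 methyl (2RS,4S,5S,6R,8S,9R,10S,11S)-9-acetoxy-5,11-bis[(tert-butyldimethylsilyl)oxy]-2,4,6,8,10-pentamethyl-3,7-dioxododecanoate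
Conditions: Ac2O, pyridine, DMAP (cat.), CH2Cl2, 0 °C
Reagents that add atoms: acetic anhydride CC(=O)OC(C)=O
Why: DMAP‑catalysed acetylation of the only free hydroxyl installs the C4′ acetate of the target at a stage where no hydroxyl differentiation is needed.

Step 11
Reactants: 21 methyl (2RS,4S,5S,6R,8S,9R,10S,11S)-9-acetoxy-5,11-bis[(tert-butyldimethylsilyl)oxy]-2,4,6,8,10-pentamethyl-3,7-dioxododecanoate
Product: 24 (1S,4R,6S,7R,8S,3′S,4′R,5′R,6′S)-3′,4,5′,6,6′,7-hexamethyl-3,5-dioxospiro[2-oxabicyclo[2.2.2]octane-8,2′-oxan]-4′-yl acetate, via dihydroxy diketo ester 22 (not isolated), via hemiketal lactone 23 (not isolated)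
Conditions: HF·pyridine, THF, 0 °C → rt; then CSA, CH2Cl2, 4 Å MS, rt
Reagents that add atoms: none
Why: Desilylation lets the C6′ hydroxyl close ring A on the C2′ ketone (hemiketal, 6‑exo‑trig) and the C1 hydroxyl lactonise with the methyl ester (6‑exo‑trig), and the acid then ionises the hemiketal to the ring‑A oxocarbenium ion, which the β‑keto‑lactone enol attacks through carbon (6‑(enolendo)‑exo‑trig, Mukaiyama/Ferrier‑type C‑alkylation of a 1,3‑dicarbonyl), closing rings B and C in one bond; axial attack trans to the equatorial C6′ methyl should set the spiro centre, the tether fixes C4, and C6 can equilibrate to the 5,6‑trans arrangement found in the target.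

**Compound list**

1 | (2S,3S)-2,3-dimethyloxirane | C[C@@H]1O[C@H]1C | starting material
2 | (2S,3R)-3-(4,4,5,5-tetramethyl-1,3,2-dioxaborolan-2-yl)butan-2-ol | C[C@H](O)[C@@H](C)B1OC(C)(C)C(C)(C)O1 | intermediate
3 | tert-butyldimethyl{[(2S,3R)-3-(4,4,5,5-tetramethyl-1,3,2-dioxaborolan-2-yl)butan-2-yl]oxy}silane | C[C@H](O[Si](C)(C)C(C)(C)C)[C@@H](C)B1OC(C)(C)C(C)(C)O1 | intermediate
4 | methacrolein (2-methylprop-2-enal) | CC(=C)C=O | starting material
5 | isopropenylmagnesium bromide | CC(=C)[Mg]Br | starting material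
6 | 2,4-dimethylpenta-1,4-dien-3-ol | CC(=C)C(O)C(C)=C | intermediate
7 | tert-butyl[(2,4-dimethylpenta-1,4-dien-3-yl)oxy]dimethylsilane | CC(=C)C(O[Si](C)(C)C(C)(C)C)C(C)=C | intermediate
8 | meso-(2R,3s,4S)-3-[(tert-butyldimethylsilyl)oxy]-2,4-dimethylpentane-1,5-diol (anti,anti) | OC[C@H](C)[C@H](O[Si](C)(C)C(C)(C)C)[C@H](C)CO | intermediate
9 | meso-(2R,3r,4S)-3-[(tert-butyldimethylsilyl)oxy]-2,4-dimethylpentanedial | O=C[C@H](C)[C@H](O[Si](C)(C)C(C)(C)C)[C@H](C)C=O | intermediate
10 | meso-(2R,3r,4S)-3-[(tert-butyldimethylsilyl)oxy]-2,4-dimethylpentanedioic acid | OC(=O)[C@H](C)[C@H](O[Si](C)(C)C(C)(C)C)[C@H](C)C(=O)O | intermediate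
11 | meso-(3R,4r,5S)-4-[(tert-butyldimethylsilyl)oxy]-3,5-dimethyloxane-2,6-dione | O=C1OC(=O)[C@@H](C)[C@@H](O[Si](C)(C)C(C)(C)C)[C@H]1C | intermediate
12 | (Z)-1-bromoprop-1-ene | C/C=C\Br | starting material
13 | (Z)-prop-1-enyllithium | C/C=C\[Li] | intermediate
14 | lithium [(2R,3S)-3-[(tert-butyldimethylsilyl)oxy]butan-2-yl][(Z)-prop-1-enyl](pinacolato)borate | [Li+].C/C=C\[B-]1(OC(C)(C)C(C)(C)O1)[C@H](C)[C@H](C)O[Si](C)(C)C(C)(C)C | intermediate
15 | (2S,3S,4R,6S,7R,8S,9S)-3,9-bis[(tert-butyldimethylsilyl)oxy]-2,4,6,8-tetramethyl-5-oxo-7-(4,4,5,5-tetramethyl-1,3,2-dioxaborolan-2-yl)decanoic acid | C[C@H](O[Si](C)(C)C(C)(C)C)[C@@H](C)[C@@H](B1OC(C)(C)C(C)(C)O1)[C@H](C)C(=O)[C@H](C)[C@H](O[Si](C)(C)C(C)(C)C)[C@H](C)C(=O)O | intermediate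
16 | (2S,3S,4R,6S,7R,8S,9S)-3,9-bis[(tert-butyldimethylsilyl)oxy]-7-hydroxy-2,4,6,8-tetramethyl-5-oxodecanoic acid | C[C@H](O[Si](C)(C)C(C)(C)C)[C@@H](C)[C@@H](O)[C@H](C)C(=O)[C@H](C)[C@H](O[Si](C)(C)C(C)(C)C)[C@H](C)C(=O)O | intermediate
17 | 3-methoxy-2-methyl-3-oxopropanoic acid (methyl hydrogen methylmalonate) | COC(=O)C(C)C(=O)O | starting material
18 | magnesium bis(3-methoxy-2-methyl-3-oxopropanoate) | COC(=O)C(C)C(=O)[O-].COC(=O)C(C)C(=O)[O-].[Mg+2] | intermediate
19 | 1-[(2S,3S,4R,6S,7R,8S,9S)-3,9-bis[(tert-butyldimethylsilyl)oxy]-7-hydroxy-2,4,6,8-tetramethyl-5-oxodecanoyl]-1H-imidazole | C[C@H](O[Si](C)(C)C(C)(C)C)[C@@H](C)[C@@H](O)[C@H](C)C(=O)[C@H](C)[C@H](O[Si](C)(C)C(C)(C)C)[C@H](C)C(=O)n1ccnc1 | intermediate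
20 | methyl (2RS,4S,5S,6R,8S,9R,10S,11S)-5,11-bis[(tert-butyldimethylsilyl)oxy]-9-hydroxy-2,4,6,8,10-pentamethyl-3,7-dioxododecanoate | C[C@H](O[Si](C)(C)C(C)(C)C)[C@@H](C)[C@@H](O)[C@H](C)C(=O)[C@H](C)[C@H](O[Si](C)(C)C(C)(C)C)[C@H](C)C(=O)C(C)C(=O)OC | intermediate
21 | methyl (2RS,4S,5S,6R,8S,9R,10S,11S)-9-acetoxy-5,11-bis[(tert-butyldimethylsilyl)oxy]-2,4,6,8,10-pentamethyl-3,7-dioxododecanoate | C[C@H](O[Si](C)(C)C(C)(C)C)[C@@H](C)[C@@H](OC(C)=O)[C@H](C)C(=O)[C@H](C)[C@H](O[Si](C)(C)C(C)(C)C)[C@H](C)C(=O)C(C)C(=O)OC | intermediate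
22 | methyl 9-acetoxy-5,11-dihydroxy-2,4,6,8,10-pentamethyl-3,7-dioxododecanoate (desilylated 21, configuration unchanged) | C[C@H](O)[C@@H](C)[C@@H](OC(C)=O)[C@H](C)C(=O)[C@H](C)[C@H](O)[C@H](C)C(=O)C(C)C(=O)OC | intermediate
23 | ring-A hemiketal δ-lactone: 2′-hydroxyoxane (C3′ Me, C4′ OAc, C5′ Me, C6′ Me as in 24) carrying at C2′ the 1-(3,5-dimethyl-4,6-dioxooxan-2-yl)ethyl group (C7, C1, C6 as in 24; C2′ and C4 unfixed) | CC(=O)O[C@@H]1[C@H](C)[C@H](C)OC(O)([C@H](C)[C@@H]2OC(=O)C(C)C(=O)[C@H]2C)[C@H]1C | intermediate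
24 | (1S,4R,6S,7R,8S,3′S,4′R,5′R,6′S)-3′,4,5′,6,6′,7-hexamethyl-3,5-dioxospiro[2-oxabicyclo[2.2.2]octane-8,2′-oxan]-4′-yl acetate (CNP0257416.2) | CC(=O)O[C@@H]1[C@H](C)[C@H](C)O[C@]2([C@H](C)[C@@H]3OC(=O)[C@@]2(C)C(=O)[C@H]3C)[C@H]1C | target

**Totals and risks**

Total step count: 11. Longest linear sequence: 9 steps (steps 3 to 11, from methacrolein and isopropenylmagnesium bromide).

Steps most likely to fail:

Step 8 (bears the label). One chiral catalyst has to choose both the alkene face and the enantiotopic carbonyl, so mismatched double selection may erode diastereomeric purity, and the acylnickel intermediate may divert into direct propenyl transfer or decarbonylation. The fallback uses known chemistry and unites the same carbons by an aldol reaction across C3′–C4′. It sets out from 11 and 3 and comes back to the route at 16. Anhydride 11 is opened by enantioselective ethylation ([Rh(cod)Cl]2, chiral phosphinooxazoline ligand, Et2Zn, THF) to ethyl keto acid F1. This is esterified with benzyl 2,2,2‑trichloroacetimidate and catalytic TfOH to benzyl ester F2. Boronate 3 undergoes Matteson homologation (LiCHCl2, THF, −100 °C, then ZnCl2) to α‑chloro boronate F3, and oxidation with NaBO3·4H2O gives aldehyde F4. The (Z)‑boron enolate of F2 (Bu2BOTf, i‑Pr2NEt, CH2Cl2, −78 °C) should add to F4 in a syn‑selective, anti‑Felkin aldol reaction to give aldol adduct F5. Hydrogenolysis (H2, Pd/C, EtOAc) then gives 16.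

Step 11. Under the equilibrating acid conditions the oxocarbenium ion may lose a proton toward C7 and expel the C1 acyloxy group (β‑elimination with opening of the lactone), the enol may attack through oxygen, C7 may epimerise through the exocyclic enol ether, or the acetyl group may migrate to the freed C6′ hydroxyl before ring A closes. The fallback replaces the thermodynamic Brønsted‑acid cascade by a kinetic Lewis‑acid step with a preformed nucleophile. It sets out from 21 and comes back at 24. Desilylation and ketalisation (HF·pyridine, then CSA, HC(OMe)3, MeOH) give methyl ketal lactone F6. Silylation of the β‑keto lactone (TMSCl, Et3N, CH2Cl2) gives silyl enol ether F7. Catalytic TMSOTf in CH2Cl2 at −78 °C then ionises the ketal and effects an intramolecular Mukaiyama‑type addition of the silyl enol ether to the oxocarbenium ion, giving 24.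

Step 1. Boryl–copper attack on the 1,2‑disubstituted epoxide may be slow, with competing base‑induced isomerisation to the allylic alcohol. The fallback gives up the boron fragment and reaches the same carbon chain by aldol chemistry. It sets out from 1 and comes back at 16. 2‑Lithio‑1,3‑dithiane (THF, −20 °C) opens epoxide 1 with inversion to hydroxy dithiane F8. TBSCl and imidazole give silyl ether F9. Hydrolysis (MeI, CaCO3, MeCN/H2O) gives aldehyde F4, which is joined to benzyl ester F2 by the boron aldol reaction described for step 8 to give aldol adduct F5, and hydrogenolysis gives 16.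

**Further compounds**

F1 | step 8 | (2S,3S,4R)-3-[(tert-butyldimethylsilyl)oxy]-2,4-dimethyl-5-oxoheptanoic acid | CCC(=O)[C@H](C)[C@H](O[Si](C)(C)C(C)(C)C)[C@H](C)C(=O)O
F2 | step 8 | benzyl (2S,3S,4R)-3-[(tert-butyldimethylsilyl)oxy]-2,4-dimethyl-5-oxoheptanoate | CCC(=O)[C@H](C)[C@H](O[Si](C)(C)C(C)(C)C)[C@H](C)C(=O)OCc1ccccc1
F3 | step 8 | tert-butyl{[(2S,3R)-4-chloro-3-methyl-4-(4,4,5,5-tetramethyl-1,3,2-dioxaborolan-2-yl)butan-2-yl]oxy}dimethylsilane (C4 epimers) | C[C@H](O[Si](C)(C)C(C)(C)C)[C@@H](C)C(Cl)B1OC(C)(C)C(C)(C)O1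
F4 | step 8 | (2R,3S)-3-[(tert-butyldimethylsilyl)oxy]-2-methylbutanal | C[C@H](O[Si](C)(C)C(C)(C)C)[C@@H](C)C=O
F5 | step 8 | benzyl (2S,3S,4R,6S,7R,8S,9S)-3,9-bis[(tert-butyldimethylsilyl)oxy]-7-hydroxy-2,4,6,8-tetramethyl-5-oxodecanoate | C[C@H](O[Si](C)(C)C(C)(C)C)[C@@H](C)[C@@H](O)[C@H](C)C(=O)[C@H](C)[C@H](O[Si](C)(C)C(C)(C)C)[C@H](C)C(=O)OCc1ccccc1
F6 | step 11 | methyl ketal of 23 (2′-methoxyoxane δ-lactone, other centres as in 23) | CC(=O)O[C@@H]1[C@H](C)[C@H](C)OC(OC)([C@H](C)[C@@H]2OC(=O)C(C)C(=O)[C@H]2C)[C@H]1C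
F7 | step 11 | trimethylsilyl enol ether of F6 (4-silyloxy-5,6-dihydro-2H-pyran-2-one) | CC(=O)O[C@@H]1[C@H](C)[C@H](C)OC(OC)([C@H](C)[C@@H]2OC(=O)C(C)=C(O[Si](C)(C)C)[C@H]2C)[C@H]1C
F8 | step 1 | (2S,3R)-3-(1,3-dithian-2-yl)butan-2-ol | C[C@H](O)[C@@H](C)C1SCCCS1
F9 | step 1 | tert-butyl{[(2S,3R)-3-(1,3-dithian-2-yl)butan-2-yl]oxy}dimethylsilane | C[C@H](O[Si](C)(C)C(C)(C)C)[C@@H](C)C1SCCCS1
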